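**Retrosynthetic overview** (germacrane numbering: ring carbons C-1 to C-10, lactone carbons C-11 to C-13, methyls C-14 on C-10 and C-15 on C-4)
1. The target is a (1(10)Z,4Z)-germacranolide: a ten-membered carbocycle with a trans-fused α-methylene-γ-lactone (O, C-6, C-7, C-11, C-12), 3-OAc, 8-OH and a 9-(2R,3R)-epoxyangelate.
2. Enabling feature: the lactone oxygen sits on C-6, which is allylic to the C-4=C-5 double bond of the ten-membered ring. The bonds O–C-6 and C-11–C-7 are therefore what a palladium-catalysed (3+2) carbo-oxygenation of a (4Z,6Z) C-4=C-5–C-6=C-7 diene with 2-bromoacrylic acid delivers, through an η3-allyl over C-4/C-5/C-6, with 8-OH steering the face.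
3. Last disconnection: C-1=C-10 by ring-closing metathesis of the seco-lactone (crotyl on C-3, isopropenyl on C-9). It is placed after the lactone so that no conjugated diene can intercept the ruthenium carbene.
4. The diene comes from Sonogashira coupling (C-5–C-6) of a Z-vinyl iodide (C-1 to C-5; C-3 by asymmetric transfer hydrogenation) with an alkyne (C-6 to C-10; C-8/C-9 by alkoxyallylboration; ester from Sharpless-derived epoxyangelic acid), then Z-selective semireduction.
5. Ring order: oxirane (step 2), γ-lactone (step 18), ten-membered carbocycle (step 19).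

Key step: step 18

Remark on the chemistry: the carboxylate is assumed to attack the η3-allylpalladium from the face opposite to the metal, as carboxylates do in chloride-containing media; the (6Z) diene geometry is chosen on that basis. Organometallic intermediates are drawn in their simplest monomeric form.

**Route**

Step 1
Reactants: 1 angelic acid, (Z)-2-methylbut-2-enoic acid
Product: 2 (Z)-2-methylbut-2-en-1-ol
Conditions: LiAlH4, Et2O, 0 °C to rt; then H2O, aq NaOH
Reagents that add atoms: none
Why: Hydride reduction of the carboxylic acid to the primary allylic alcohol leaves the trisubstituted Z-alkene untouched, so the angelate geometry is kept.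

Step 2
Reactants: 2 (Z)-2-methylbut-2-en-1-ol
Product: 3 [(2S,3R)-2,3-dimethyloxiran-2-yl]methanol
Conditions: t-BuOOH, Ti(OiPr)4 (10 mol %), L-(+)-diethyl tartrate (12 mol %), 4 Å molecular sieves, CH2Cl2, −20 °C
Reagents that add atoms: tert-butyl hydroperoxide (CC(C)(C)OO)
Why: Sharpless asymmetric epoxidation; the L-(+)-tartrate titanium complex should deliver oxygen to the face that gives the (2S,3R)-epoxy alcohol, and the Z geometry fixes the two methyl groups trans.

Step 3
Reactants: 3 [(2S,3R)-2,3-dimethyloxiran-2-yl]methanol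
Product: 4 (2R,3R)-2,3-dimethyloxirane-2-carboxylic acid
Conditions: RuCl3·xH2O (2 mol %), NaIO4, CCl4/MeCN/H2O, rt
Reagents that add atoms: water (O)
Why: Sharpless ruthenium tetroxide oxidation takes the primary alcohol through the aldehyde hydrate to the acid without touching the epoxide; the C-2 descriptor becomes R only because the priorities change.

Step 4
Reactants: 5 2-methylprop-2-en-1-ol
Product: 6 3-(methoxymethoxy)-2-methylprop-1-ene
Conditions: MOMCl, iPr2NEt, CH2Cl2, 0 °C to rt
Reagents that add atoms: chloromethyl methyl ether (COCCl)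
Why: O-alkylation of the primary alcohol under amine base (MOM protection).

Step 5
Reactants: 6 3-(methoxymethoxy)-2-methylprop-1-ene; 7 3-(trimethylsilyl)prop-2-ynal
Product: 10 (3R,4R)-4-(methoxymethoxy)-5-methyl-1-(trimethylsilyl)hex-5-en-1-yn-3-ol, via lithiated methallyl ether 8 (not isolated), via Z-alkoxyallylborane 9 (not isolated)
Conditions: s-BuLi, THF, −78 °C; (−)-Ipc2BOMe (from (+)-α-pinene); BF3·OEt2; then 7, −78 °C; HOCH2CH2NH2 work-up
Reagents that add atoms: none
Why: Brown γ-alkoxyallylboration; the chelated Z-allyllithium is trapped on boron, the chair Zimmerman–Traxler transition state of the Z-γ-alkoxyallylborane should give the syn diol monoether, and the isopinocampheyl groups should direct attack to the Si face of the ynal, setting 3R and 4R.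

Step 6
Reactants: 10 (3R,4R)-4-(methoxymethoxy)-5-methyl-1-(trimethylsilyl)hex-5-en-1-yn-3-ol
Product: 11 tert-butyl{[(3R,4R)-4-(methoxymethoxy)-5-methyl-1-(trimethylsilyl)hex-5-en-1-yn-3-yl]oxy}dimethylsilane
Conditions: TBSOTf, 2,6-lutidine, CH2Cl2, −78 to 0 °C
Reagents that add atoms: tert-butyldimethylsilyl trifluoromethanesulfonate (CC(C)(C)[Si](C)(C)OS(=O)(=O)C(F)(F)F)
Why: Silylation of the secondary propargylic alcohol with the reactive silyl triflate, so that the two oxygens of the diol can be told apart.

Step 7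
Reactants: 11 tert-butyl{[(3R,4R)-4-(methoxymethoxy)-5-methyl-1-(trimethylsilyl)hex-5-en-1-yn-3-yl]oxy}dimethylsilane
Product: 12 (3R,4R)-4-[(tert-butyldimethylsilyl)oxy]-2-methyl-6-(trimethylsilyl)hex-1-en-5-yn-3-ol
Conditions: Me2BBr, CH2Cl2, −78 °C; then aq NaHCO3
Reagents that add atoms: none
Why: Lewis-acid cleavage of the MOM acetal by the bromoborane at −78 °C, a temperature at which the TBS ether, the silylalkyne and the allylic C–O bond should survive.

Step 8
Reactants: 12 (3R,4R)-4-[(tert-butyldimethylsilyl)oxy]-2-methyl-6-(trimethylsilyl)hex-1-en-5-yn-3-ol; 4 (2R,3R)-2,3-dimethyloxirane-2-carboxylic acid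
Product: 14 (3R,4R)-4-[(tert-butyldimethylsilyl)oxy]-2-methyl-6-(trimethylsilyl)hex-1-en-5-yn-3-yl (2R,3R)-2,3-dimethyloxirane-2-carboxylate, via mixed anhydride 13 (not isolated)
Conditions: 4, 2,4,6-trichlorobenzoyl chloride, Et3N, THF, rt; then 12, DMAP, toluene, rt
Reagents that add atoms: none
Why: Yamaguchi esterification; the mixed anhydride of the hindered α-quaternary epoxy acid is attacked at the glycidic carbonyl by the secondary alcohol under DMAP catalysis, and no stereocentre is touched.

Step 9
Reactants: 14 (3R,4R)-4-[(tert-butyldimethylsilyl)oxy]-2-methyl-6-(trimethylsilyl)hex-1-en-5-yn-3-yl (2R,3R)-2,3-dimethyloxirane-2-carboxylate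
Product: 15 (3R,4R)-4-hydroxy-2-methylhex-1-en-5-yn-3-yl (2R,3R)-2,3-dimethyloxirane-2-carboxylate
Conditions: TBAF, AcOH, THF, 0 °C to rt
Reagents that add atoms: none
Why: Fluoride desilylation cleaves both the O–Si and the C(sp)–Si bond, and the acetic acid buffer keeps the liberated alkoxide protonated so that the neighbouring ester should not migrate.

Step 10
Reactants: 16 (E)-pent-3-enoic acid
Product: 17 (E)-N-methoxy-N-methylpent-3-enamide
Conditions: MeNH(OMe)·HCl, EDC·HCl, N-methylmorpholine, CH2Cl2, 0 °C to rt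
Reagents that add atoms: N,O-dimethylhydroxylamine hydrochloride (CNOC.Cl)
Why: Carbodiimide amide coupling gives the Weinreb amide under conditions too mild to move the β,γ-double bond into conjugation.

Step 11
Reactants: 17 (E)-N-methoxy-N-methylpent-3-enamide; 18 ethynyltrimethylsilane
Product: 20 (E)-1-(trimethylsilyl)hept-5-en-1-yn-3-one, via lithium acetylide 19 (not isolated)
Conditions: 18, n-BuLi, THF, −78 °C; then 17, −78 to −20 °C; AcOH quench
Reagents that add atoms: none
Why: Weinreb ketone synthesis; the acetylide adds once, the chelated tetrahedral adduct holds until the cold acidic quench, and the non-conjugated ynone is used without exposure to base.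

Step 12
Reactants: 20 (E)-1-(trimethylsilyl)hept-5-en-1-yn-3-one
Product: 21 (3S,5E)-1-(trimethylsilyl)hept-5-en-1-yn-3-ol
Conditions: RuCl[(S,S)-TsDPEN](p-cymene) (2 mol %), i-PrOH, rt
Reagents that add atoms: none
Why: Noyori asymmetric transfer hydrogenation of an ynone; the alkynyl group takes the place an aryl group takes in the transition state, so the (S,S)-catalyst should give the (S)-propargylic alcohol.

Step 13
Reactants: 21 (3S,5E)-1-(trimethylsilyl)hept-5-en-1-yn-3-ol
Product: 22 (3S,5E)-hept-5-en-1-yn-3-ol
Conditions: K2CO3 (cat.), MeOH, 0 °C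
Reagents that add atoms: none
Why: Base-catalysed methanolysis of the alkynyl C–Si bond (protodesilylation).

Step 14
Reactants: 22 (3S,5E)-hept-5-en-1-yn-3-ol
Product: 24 (1Z,3S,5E)-1-iodo-2-methylhepta-1,5-dien-3-ol, via alkenylmagnesium alkoxide 23 (not isolated)
Conditions: MeMgBr (3 equiv), CuI (10 mol %), Et2O/THF, −10 °C to rt; then I2, −78 to 0 °C; H2O
Reagents that add atoms: methylmagnesium bromide (C[Mg]Br); iodine (II)
Why: Copper-catalysed, alkoxide-directed anti carbomagnesiation of the propargylic alcohol puts methyl on the proximal carbon and magnesium on the terminal carbon in a five-membered chelate, and iodinolysis with retention should give the Z-vinyl iodide; C-3 is untouched.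

Step 15
Reactants: 24 (1Z,3S,5E)-1-iodo-2-methylhepta-1,5-dien-3-ol
Product: 25 (1Z,3S,5E)-1-iodo-2-methylhepta-1,5-dien-3-yl acetate
Conditions: Ac2O, pyridine, DMAP (cat.), CH2Cl2, 0 °C
Reagents that add atoms: acetic anhydride (CC(=O)OC(C)=O)
Why: DMAP-catalysed acetylation of the secondary allylic alcohol installs the C-3 acetate of the target.

Step 16
Reactants: 25 (1Z,3S,5E)-1-iodo-2-methylhepta-1,5-dien-3-yl acetate; 15 (3R,4R)-4-hydroxy-2-methylhex-1-en-5-yn-3-yl (2R,3R)-2,3-dimethyloxirane-2-carboxylate
Product: 26 (3R,4R,7Z,9S,11E)-9-(acetyloxy)-4-hydroxy-2,8-dimethyltrideca-1,7,11-trien-5-yn-3-yl (2R,3R)-2,3-dimethyloxirane-2-carboxylate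
Conditions: PdCl2(PPh3)2 (3 mol %), CuI (6 mol %), Et3N, THF, rt
Reagents that add atoms: none
Why: Sonogashira coupling of the Z-vinyl iodide with the terminal alkyne at room temperature proceeds with retention of alkene geometry and should tolerate the free hydroxyl, the esters and the epoxide.

Step 17
Reactants: 26 (3R,4R,7Z,9S,11E)-9-(acetyloxy)-4-hydroxy-2,8-dimethyltrideca-1,7,11-trien-5-yn-3-yl (2R,3R)-2,3-dimethyloxirane-2-carboxylate
Product: 27 (3R,4R,5Z,7Z,9S,11E)-9-(acetyloxy)-4-hydroxy-2,8-dimethyltrideca-1,5,7,11-tetraen-3-yl (2R,3R)-2,3-dimethyloxirane-2-carboxylate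
Conditions: Zn (activated with Cu(OAc)2 and AgNO3), MeOH/H2O, rt to 40 °C
Reagents that add atoms: none
Why: Boland semireduction; activated zinc reduces the conjugated triple bond, which the propargylic hydroxyl activates, by syn delivery of hydrogen to the Z-alkene and should not reduce double bonds.

Step 18
Reactants: 27 (3R,4R,5Z,7Z,9S,11E)-9-(acetyloxy)-4-hydroxy-2,8-dimethyltrideca-1,5,7,11-tetraen-3-yl (2R,3R)-2,3-dimethyloxirane-2-carboxylate; 28 2-bromoacrylic acid
Product: 29 (1R,2R)-1-{(2R,3R)-2-[(1Z,3S,5E)-3-(acetyloxy)-2-methylhepta-1,5-dien-1-yl]-4-methylidene-5-oxooxolan-3-yl}-1-hydroxy-3-methylbut-3-en-2-yl (2R,3R)-2,3-dimethyloxirane-2-carboxylate (the seco-lactone; 6R,7R in germacrane numbering)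
Conditions: 28 (1.5 equiv), Pd(OAc)2 (10 mol %), n-Bu4NCl (1 equiv), NaHCO3 (2.5 equiv), DMF, 50 °C
Reagents that add atoms: none
Why: Proposed new method: zerovalent palladium formed from Pd(OAc)2 should insert into the C–Br bond of the bromoacrylate, the α-carboxyvinylpalladium should add syn across C-6=C-7 with carbon going to C-7 (the CH terminus of the diene, not the fully substituted C-4), and the η3-allylpalladium over C-4/C-5/C-6 should be captured at C-6 by the tethered carboxylate from the face opposite to the metal, which returns zerovalent palladium and keeps the Z C-4=C-5 bond because the tertiary allyl terminus does not isomerise through a σ-complex before closure; the closest known reaction type is the Larock heteroannulation of 1,3-dienes with ortho-halo benzoic acids, phenols, anilines and functionalised vinylic halides, which has not been shown for 2-bromoacrylic acid on an internal (Z,Z)-diene with a neighbouring hydroxyl. The only ring closed is the γ-lactone, by 5-exo attack of oxygen on the allyl terminus C-6 (closure at tertiary C-4 would give a seven-membered ring and is disfavoured). C-7 is set in the carbopalladation: allylic 1,3-strain in the Z-alkene holds H-8 in the alkene plane, so one face carries the small 8-OH and the other the bulky C-9 branch (ester and isopropenyl), and the palladium species, coordinated or hydrogen-bonded to 8-OH, should add on the hydroxyl face, which gives 7R. C-6 follows stereospecifically, because syn carbopalladation and anti C–O bond formation amount to net anti addition across a Z-alkene and therefore to the trans-lactone with 6R; chloride is added to keep the carboxylate off the metal and suppress the inner-sphere pathway that would give the cis-lactone. The step needs chemoselectivity for the diene, secured by the substitution of the other alkenes (E-1,2-disubstituted crotyl and 1,1-disubstituted isopropenyl, both unconjugated and undirected), and phosphine-free conditions are chosen so that the allylic acetate and the allylic ester are not ionised.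

Step 19
Reactants: 29 the seco-lactone
Product: 30 CNP0137407.10, (3S,6R,7R,8R,9R)-3-acetoxy-8-hydroxy-9-{[(2R,3R)-2,3-dimethyloxirane-2-carbonyl]oxy}germacra-1(10)Z,4Z,11(13)-trien-12,6-olide
Conditions: second-generation Grubbs catalyst RuCl2(=CHPh)(H2IMes)(PCy3) (10 mol %), toluene (0.5 mM), 80 °C
Reagents that add atoms: none
Why: Ring-closing metathesis between the crotyl alkene (initiation site) and the isopropenyl group releases propene; the trans-fused lactone and the Z C-4=C-5 alkene pre-organise the chain, and the ten-membered ring should favour the Z trisubstituted C-1=C-10 alkene.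

**Compound list**
1 | angelic acid, (Z)-2-methylbut-2-enoic acid | C/C=C(/C)C(=O)O | starting material
2 | (Z)-2-methylbut-2-en-1-ol | C/C=C(/C)CO | intermediate
3 | [(2S,3R)-2,3-dimethyloxiran-2-yl]methanol | OC[C@]1(C)O[C@@H]1C | intermediate
4 | (2R,3R)-2,3-dimethyloxirane-2-carboxylic acid | OC(=O)[C@]1(C)O[C@@H]1C | intermediate
5 | 2-methylprop-2-en-1-ol | C=C(C)CO | starting material
6 | 3-(methoxymethoxy)-2-methylprop-1-ene | C=C(C)COCOC | intermediate
7 | 3-(trimethylsilyl)prop-2-ynal | C[Si](C)(C)C#CC=O | starting material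
8 | [1-(methoxymethoxy)-2-methylallyl]lithium (not isolated) | [Li]C(OCOC)C(C)=C | intermediate
9 | [(Z)-3-(methoxymethoxy)-2-methylallyl]diisopinocampheylborane, isopinocampheyl groups from (+)-α-pinene (not isolated) | COCO/C=C(/C)CB([C@@H]1C[C@@H]2C[C@H]([C@H]1C)C2(C)C)[C@@H]1C[C@@H]2C[C@H]([C@H]1C)C2(C)C | intermediate
10 | (3R,4R)-4-(methoxymethoxy)-5-methyl-1-(trimethylsilyl)hex-5-en-1-yn-3-ol | C[Si](C)(C)C#C[C@@H](O)[C@H](OCOC)C(C)=C | intermediate
11 | tert-butyl{[(3R,4R)-4-(methoxymethoxy)-5-methyl-1-(trimethylsilyl)hex-5-en-1-yn-3-yl]oxy}dimethylsilane | C[Si](C)(C)C#C[C@@H](O[Si](C)(C)C(C)(C)C)[C@H](OCOC)C(C)=C | intermediate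
12 | (3R,4R)-4-[(tert-butyldimethylsilyl)oxy]-2-methyl-6-(trimethylsilyl)hex-1-en-5-yn-3-ol | C[Si](C)(C)C#C[C@@H](O[Si](C)(C)C(C)(C)C)[C@H](O)C(C)=C | intermediate
13 | (2R,3R)-2,3-dimethyloxirane-2-carboxylic 2,4,6-trichlorobenzoic anhydride (not isolated) | O=C(OC(=O)[C@]1(C)O[C@@H]1C)c1c(Cl)cc(Cl)cc1Cl | intermediate
14 | (3R,4R)-4-[(tert-butyldimethylsilyl)oxy]-2-methyl-6-(trimethylsilyl)hex-1-en-5-yn-3-yl (2R,3R)-2,3-dimethyloxirane-2-carboxylate | C[Si](C)(C)C#C[C@@H](O[Si](C)(C)C(C)(C)C)[C@H](OC(=O)[C@]1(C)O[C@@H]1C)C(C)=C | intermediate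
15 | (3R,4R)-4-hydroxy-2-methylhex-1-en-5-yn-3-yl (2R,3R)-2,3-dimethyloxirane-2-carboxylate | C#C[C@@H](O)[C@H](OC(=O)[C@]1(C)O[C@@H]1C)C(C)=C | intermediate
16 | (E)-pent-3-enoic acid | C/C=C/CC(=O)O | starting material
17 | (E)-N-methoxy-N-methylpent-3-enamide | C/C=C/CC(=O)N(C)OC | intermediate
18 | ethynyltrimethylsilane | C#C[Si](C)(C)C | starting material
19 | lithium (trimethylsilyl)acetylide (not isolated) | [Li]C#C[Si](C)(C)C | intermediate
20 | (E)-1-(trimethylsilyl)hept-5-en-1-yn-3-one | C/C=C/CC(=O)C#C[Si](C)(C)C | intermediate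
21 | (3S,5E)-1-(trimethylsilyl)hept-5-en-1-yn-3-ol | C/C=C/C[C@H](O)C#C[Si](C)(C)C | intermediate
22 | (3S,5E)-hept-5-en-1-yn-3-ol | C/C=C/C[C@H](O)C#C | intermediate
23 | bromomagnesium (1Z,3S,5E)-1-(bromomagnesio)-2-methylhepta-1,5-dien-3-olate (not isolated) | C/C=C/C[C@H](O[Mg]Br)/C(C)=C\[Mg]Br | intermediate
24 | (1Z,3S,5E)-1-iodo-2-methylhepta-1,5-dien-3-ol | C/C=C/C[C@H](O)/C(C)=C\I | intermediate
25 | (1Z,3S,5E)-1-iodo-2-methylhepta-1,5-dien-3-yl acetate | C/C=C/C[C@H](OC(C)=O)/C(C)=C\I | intermediate
26 | (3R,4R,7Z,9S,11E)-9-(acetyloxy)-4-hydroxy-2,8-dimethyltrideca-1,7,11-trien-5-yn-3-yl (2R,3R)-2,3-dimethyloxirane-2-carboxylate | C/C=C/C[C@H](OC(C)=O)/C(C)=C\C#C[C@@H](O)[C@H](OC(=O)[C@]1(C)O[C@@H]1C)C(C)=C | intermediate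
27 | (3R,4R,5Z,7Z,9S,11E)-9-(acetyloxy)-4-hydroxy-2,8-dimethyltrideca-1,5,7,11-tetraen-3-yl (2R,3R)-2,3-dimethyloxirane-2-carboxylate | C/C=C/C[C@H](OC(C)=O)/C(C)=C\C=C/[C@@H](O)[C@H](OC(=O)[C@]1(C)O[C@@H]1C)C(C)=C | intermediate
28 | 2-bromoacrylic acid | C=C(Br)C(=O)O | starting material
29 | seco-lactone, (1R,2R)-1-{(2R,3R)-2-[(1Z,3S,5E)-3-(acetyloxy)-2-methylhepta-1,5-dien-1-yl]-4-methylidene-5-oxooxolan-3-yl}-1-hydroxy-3-methylbut-3-en-2-yl (2R,3R)-2,3-dimethyloxirane-2-carboxylate | C/C=C/C[C@H](OC(C)=O)/C(C)=C\[C@H]1OC(=O)C(=C)[C@@H]1[C@@H](O)[C@H](OC(=O)[C@]2(C)O[C@@H]2C)C(C)=C | intermediate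
30 | CNP0137407.10, (3S,6R,7R,8R,9R)-3-acetoxy-8-hydroxy-9-{[(2R,3R)-2,3-dimethyloxirane-2-carbonyl]oxy}germacra-1(10)Z,4Z,11(13)-trien-12,6-olide | C=C1C(=O)O[C@@H]2/C=C(/C)[C@@H](OC(C)=O)C/C=C(/C)[C@@H](OC(=O)[C@]3(C)O[C@@H]3C)[C@H](O)[C@@H]12 | target

**Step count**
Total: 19 steps. Longest linear sequence: 10 steps (steps 4 to 9, then 16 to 19; the branch 10 to 15, then 16 to 19, is equally long).

**Steps most likely to fail**

1. Step 18 (the proposed method). What may go wrong: addition of the vinylpalladium to the other face of C-7 or inner-sphere C–O bond formation, which would give the other trans-lactone or the cis-lactone; β-hydride loss to a triene instead of ring closure; ionisation of the allylic esters. The fallback uses known oxidative free-radical chemistry in place of palladium. It sets out from 27: Mn(OAc)3·2H2O and malonic acid in AcOH at 60 °C should add the malonyl radical to C-7, oxidise the allyl radical and close the carboxyl on C-6 to the trans-lactone, giving the α-carboxy lactone F1. Decarboxylative Mannich methylenation (aqueous CH2O, Et2NH, then NaOAc/AcOH, heat) should then give 29, where the fallback comes back to the route.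

2. Step 19. What may go wrong: intermolecular metathesis, including at the exocyclic methylene of the lactone, outrunning closure of the strained ten-membered ring, or closure to the E isomer. The fallback masks the methylene before ring closure. It sets out from 29: conjugate addition of thiophenol (catalytic Et3N, THF) should give the sulfide F2 as C-11 epimers. Ring-closing metathesis under the conditions of step 19 should give the macrocyclic sulfide F3, and NaIO4 in MeOH/H2O the sulfoxide F4. Thermal syn-elimination (toluene, 110 °C, CaCO3) should restore the methylene and give 30, where the fallback comes back to the route.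

3. Step 17. What may go wrong: over-reduction, stalling on the zinc surface, reductive loss of the ester next to the alkyne, or Z to E drift of the diene. The fallback builds the Z,Z-diene by cross-coupling and bypasses 26. It sets out from 15: rhodium-catalysed trans-hydroboration (pinacolborane, [Rh(cod)Cl]2, P(iPr)3, Et3N, cyclohexane) should give the (Z)-alkenylboronate F5. Suzuki–Miyaura coupling of F5 with 25 (Pd(PPh3)4, aqueous K3PO4, THF, rt), with retention at both partners, should give 27, where the fallback comes back to the route.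

**Further compounds**
F1 | step 18 | α-carboxy lactone, 29 with H and CO2H on C-11 in place of the methylidene group (C-11 epimers) | C/C=C/C[C@H](OC(C)=O)/C(C)=C\[C@H]1OC(=O)C(C(=O)O)[C@@H]1[C@@H](O)[C@H](OC(=O)[C@]2(C)O[C@@H]2C)C(C)=C
F2 | step 19 | 13-(phenylsulfanyl)-11,13-dihydro derivative of 29 (C-11 epimers) | C/C=C/C[C@H](OC(C)=O)/C(C)=C\[C@H]1OC(=O)C(CSc2ccccc2)[C@@H]1[C@@H](O)[C@H](OC(=O)[C@]2(C)O[C@@H]2C)C(C)=C
F3 | step 19 | 13-(phenylsulfanyl)-11,13-dihydro derivative of 30 (C-11 epimers) | c1ccccc1SCC1C(=O)O[C@@H]2/C=C(/C)[C@@H](OC(C)=O)C/C=C(/C)[C@@H](OC(=O)[C@]3(C)O[C@@H]3C)[C@H](O)[C@@H]12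
F4 | step 19 | 13-(phenylsulfinyl)-11,13-dihydro derivative of 30 (epimers at C-11 and sulfur) | O=S(c1ccccc1)CC1C(=O)O[C@@H]2/C=C(/C)[C@@H](OC(C)=O)C/C=C(/C)[C@@H](OC(=O)[C@]3(C)O[C@@H]3C)[C@H](O)[C@@H]12
F5 | step 17 | (3R,4R,5Z)-4-hydroxy-2-methyl-6-(4,4,5,5-tetramethyl-1,3,2-dioxaborolan-2-yl)hexa-1,5-dien-3-yl (2R,3R)-2,3-dimethyloxirane-2-carboxylate | CC1(C)OB(/C=C\[C@@H](O)[C@H](OC(=O)[C@]2(C)O[C@@H]2C)C(C)=C)OC1(C)C
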